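At a given age, the share of the charge that stands as intermediate A stays put in these runs when the charge changes.

| flask | substrate | capture agent | remark | time |
|---|---|---|---|---|
| south-east | 0.10 M | 0.010 M | run made earlier |  |
| north | 0.10 M | 0.0050 M | run made earlier |  |
| north-east | 0.10 M | 0.020 M | run made earlier |  |
| east | 0.15 M | 0.010 M | run made earlier |  |
| epsilon | 0.10 M | 0.0100 M | a closed flask charged with all of it at once and left for 30 d | 30 d |
| delta | 0.10 M | 0.0100 M | one stirred flow tank at steady state, fed with the mixture as stated, mean residence time 30 d |  |
| zeta | 0.10 M (fed, over 24.0 d) | 0.0100 M | all but substrate at the start; substrate goes in evenly over 24.0 d, the run ends at 30 d | 30 d |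

| run | time / d | intermediate A / % | product / % |
|---|---|---|---|
| south-east | 2.50 | 26.1 | 0.1 |
| south-east | 4.00 | 34.3 | 0 |
| south-east | 6.00 | 39.6 | 1.7 |
| south-east | 10.0 | 39.2 | 8.6 |
| south-east | 20.0 | 22.4 | 38.6 |
| south-east | 30.0 | 8.5 | 66.1 |
| north | 2.50 | 25.2 | 0.8 |
| north | 4.00 | 34.8 | 0.2 |
| north | 6.00 | 39.7 | 2.1 |
| north | 10.0 | 38.8 | 8.6 |
| north | 20.0 | 22.6 | 39.1 |
| north | 30.0 | 9.9 | 67.2 |
| north-east | 2.08 | 22.6 | 0.1 |
| north-east | 6.00 | 39.5 | 1.9 |
| north-east | 10.0 | 39.6 | 8.0 |
| north-east | 15.0 | 31.3 | 21.8 |
| north-east | 25.0 | 15.2 | 49.4 |
| north-east | 30.0 | 9.9 | 60.9 |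
| east | 2.50 | 26.1 | 0.3 |
| east | 8.00 | 41.0 | 3.4 |
| east | 15.0 | 31.0 | 21.9 |
| east | 20.0 | 22.0 | 39.0 |
| east | 30.0 | 8.8 | 65.3 |

(scatter of a reading: 0.5 percentage points)

- the stated concentrations are those of everything mixed, before any reaction; amounts are the same in each set-up
- the feed brings no volume worth counting
- the earlier runs were made in a closed, stirred flask

- the set-up with the highest amount of intermediate A at the outlet or at the end, in percent of the substrate put in ("none" if the first two lie within 2 percentage points) (epsilon / delta / zeta / none)
- amount of intermediate A at the outlet or at the end, in percent of the substrate put in, epsilon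
- amount of intermediate A at the outlet or at the end, in percent of the substrate put in, delta
- amount of intermediate A at the outlet or at the end, in percent of the substrate put in, zeta

I read the tables across at one age first. At 6.00 d, with [capture agent] going from 0.0050 M to 0.020 M, intermediate A reads 39.7%, 39.6% and 39.5%, so the spread is within the scatter of 0.5 percentage points. At 20.0 d, with [substrate] going from 0.10 M to 0.15 M, it reads 22.4% and 22.0%. I therefore treat the steps into and out of intermediate A as first-order: each portion of substrate ages along one curve, and a vessel matters through the ages it holds.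

Reading down the columns, the top lies between 6.00 d and 10.0 d, and the highest reading is 41.0% at 8.00 d, in the east run. My zero of the scale is two steps with one equal constant k: the share is then k·age·exp(−k·age), with its top at age one over k and a height of 36.8%. One over the time of the top gives 0.125 /d, my equal-rates clock, k. The reading stands higher than that zero, so I multiply the curve by h = 1.11.

Epsilon holds one age, 30 d, which gives 9.83%. Delta's outlet holds ages spread exponentially around 30 d, which turns the curve into h·kτ over the square of one plus kτ, or 18.5%. Zeta holds ages spread evenly from 6.00 d to 30 d, and the average of the curve over them is 26.6%. So I expect zeta to be highest, with a lead of 8 points over delta, more than the margin.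

The forecast, made from the same runs, gives 9.3%, 18.2% and 25.9% and says: “Zeta is best.”

    substrate → intermediate A (k = 9.86 × 10⁻⁵ /min)
    intermediate A → intermediate B (k = 7.94 × 10⁻⁵ /min)
    intermediate B → intermediate C (k = 9.99 × 10⁻⁵ /min)
    intermediate C → product (k = 2.57 × 10⁻⁴ /min)
    intermediate B + capture agent → trapped intermediate (k = 0.00114 /M/min)

The flasks give 9.37% for epsilon, 18.3% for delta and 26.0% for zeta, so zeta stands highest. A neighbour of epsilon takes 0.17 M of substrate, with everything else held. Neither k nor h contains a charge, so the curve at 30 d again gives 9.83% for this neighbour. The neighbour gives 9.37%, with 1.4% of its substrate left. Of its capture agent, 25% of its own charge remains, against 44% in epsilon.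

(The numbers in the tables were generated by integration for an exercise; the scatter is artificial.)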